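Assumption: the target has no stereocentre and no stereodefined double bond, so the SMILES is taken as the complete structure (achiral; the aryl–indole axes are not configurationally fixed).

**Retrosynthetic overview**
1. Target 18 ⇐ para-methoxyphenol 16 by phenol-to-quinone oxidation and hydrolysis of the vinylogous methyl ester; 16 ⇐ 15 by acid removal of O-tBu and C-SiEt3.
2. Key disconnection: 15 ⇐ diyne 13 + two 2-iodoaniline, a twofold Larock heteroannulation; the SiEt3 group and the tertiary alkyl group steer the central ring onto C3 of each indole.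
3. 13 ⇐ 10 by two ortho-metalations of the equivalent C–H pair (O-tBu first, then prenyl).
4. 10 ⇐ 2,6-dimethoxy-1,4-benzoquinone + two different lithium acetylides, then SnCl2 aromatisation; enyne 5 ⇐ prenylmagnesium chloride + Weinreb amide, then ketone-to-alkyne conversion.
5. Ring order: the central carbocycle is bought as the quinone (aromatised in step 3, re-oxidised in step 8); the benzo rings are bought in 2-iodoaniline; both pyrrole rings close together in step 6.

**Route**

Step 1
Reactants: 1 N-methoxy-N-methylacetamide; 2 prenylmagnesium chloride (3-methylbut-2-enylmagnesium chloride, THF solution)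
Product: 3 3,3-dimethylpent-4-en-2-one
Conditions: THF, −78 °C to 0 °C; 1 M HCl
Reagents that add atoms: none
Why: Weinreb ketone synthesis in which the allylic magnesium reagent attacks through its γ-carbon (SE2′), so the quaternary 1,1-dimethylallyl carbon forms directly and the chelated tetrahedral intermediate prevents over-addition; no stereocentre is formed.

Step 2
Reactants: 3 3,3-dimethylpent-4-en-2-one
Product: 5 3,3-dimethylpent-4-en-1-yne, via enol phosphate 4 (not isolated)
Conditions: LiN(i-Pr)2 (1.05 equiv), THF, −78 °C; ClP(O)(OEt)2, −78 °C to rt; LiN(i-Pr)2 (2.3 equiv), −78 °C to rt; H2O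
Reagents that add atoms: none
Why: Negishi methyl-ketone-to-alkyne conversion, in which enolisation is possible only at the methyl group (the other α-carbon is quaternary) and the enol phosphate undergoes base-induced β-elimination to the acetylide, protonated on quench; no stereocentre.

Step 3
Reactants: 5 3,3-dimethylpent-4-en-1-yne; 6 2,6-dimethoxy-1,4-benzoquinone; 7 (triethylsilyl)acetylene
Product: 10 2-(3,3-dimethylpent-4-en-1-yn-1-yl)-1,3-dimethoxy-5-[(triethylsilyl)ethynyl]benzene, via alkynyl quinol 8 (not isolated), via dialkynyl diol 9 (not isolated)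
Conditions: 5, n-BuLi, THF, −78 °C, added to 6 (1.05 equiv), −78 °C; then LiC≡CSiEt3 (from 7 + n-BuLi, 3 equiv), −78 °C to rt; then SnCl2·2H2O, 10% aq HCl, THF, rt
Reagents that add atoms: none
Why: Sequential 1,2-addition of two lithium acetylides to a quinone followed by SnCl2 reductive aromatisation, in which the first acetylide attacks C1 (the only carbonyl that is not a vinylogous ester), the second is forced onto the remaining carbonyl, and tin dichloride removes both tertiary hydroxyls of the cis/trans diol mixture so the transient stereocentres vanish in the arene.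

Step 4
Reactants: 10 2-(3,3-dimethylpent-4-en-1-yn-1-yl)-1,3-dimethoxy-5-[(triethylsilyl)ethynyl]benzene
Product: 11 1-tert-butoxy-3-(3,3-dimethylpent-4-en-1-yn-1-yl)-2,4-dimethoxy-6-[(triethylsilyl)ethynyl]benzene
Conditions: s-BuLi (1.1 equiv), TMEDA, THF, −78 °C; MgBr2·OEt2, −78 °C to 0 °C; PhCO3t-Bu, 0 °C to rt; aq NH4Cl
Reagents that add atoms: tert-butyl perbenzoate, CC(C)(C)OOC(=O)c1ccccc1
Why: Directed ortho-metalation followed by electrophilic tert-butoxylation of the arylmagnesium bromide with a perester (Lawesson–Yang type), regiochemically unambiguous because the two ring hydrogens are equivalent and each lies between a methoxy group and an alkynyl group; no stereocentre.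

Step 5
Reactants: 11 1-tert-butoxy-3-(3,3-dimethylpent-4-en-1-yn-1-yl)-2,4-dimethoxy-6-[(triethylsilyl)ethynyl]benzene; 12 prenyl bromide (1-bromo-3-methylbut-2-ene)
Product: 13 1-tert-butoxy-3-(3,3-dimethylpent-4-en-1-yn-1-yl)-2,4-dimethoxy-5-(3-methylbut-2-en-1-yl)-6-[(triethylsilyl)ethynyl]benzene
Conditions: s-BuLi (1.1 equiv), TMEDA, THF, −78 °C; CuBr·SMe2 (10 mol %); 12, −78 °C to 0 °C
Reagents that add atoms: none
Why: Second directed ortho-metalation at the only remaining ring C–H (flanked by methoxy and alkynyl) followed by copper-catalysed SN2 allylation with prenyl bromide; no stereocentre.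

Step 6
Reactants: 13 1-tert-butoxy-3-(3,3-dimethylpent-4-en-1-yn-1-yl)-2,4-dimethoxy-5-(3-methylbut-2-en-1-yl)-6-[(triethylsilyl)ethynyl]benzene; 14 2-iodoaniline (3 equiv)
Product: 15 1-tert-butoxy-2,4-dimethoxy-3-[2-(2-methylbut-3-en-2-yl)-1H-indol-3-yl]-5-(3-methylbut-2-en-1-yl)-6-[2-(triethylsilyl)-1H-indol-3-yl]benzene
Conditions: Pd(OAc)2 (10 mol %), LiCl (2 equiv), K2CO3 (6 equiv), DMF, 100 °C
Reagents that add atoms: none
Why: Twofold Larock heteroannulation, in which each arylpalladium iodide adds syn across one alkyne with palladium on the carbon carrying the bulkier SiEt3 or tertiary alkyl group and C–N reductive elimination then closes both pyrrole rings in the same operation with the central ring on C3 of each indole; no stereocentre.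

Step 7
Reactants: 15 1-tert-butoxy-2,4-dimethoxy-3-[2-(2-methylbut-3-en-2-yl)-1H-indol-3-yl]-5-(3-methylbut-2-en-1-yl)-6-[2-(triethylsilyl)-1H-indol-3-yl]benzene
Product: 16 6-(1H-indol-3-yl)-2,4-dimethoxy-3-[2-(2-methylbut-3-en-2-yl)-1H-indol-3-yl]-5-(3-methylbut-2-en-1-yl)phenol
Conditions: TFA/CH2Cl2 (1:9), 0 °C to rt; aq NaHCO3
Reagents that add atoms: none
Why: Acidolysis, in which trifluoroacetic acid cleaves the aryl tert-butyl ether by an E1 path and removes the indole 2-silyl group by ipso-protodesilylation (β-silyl cation) while the methyl ethers stay intact; no stereocentre.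

Step 8
Reactants: 16 6-(1H-indol-3-yl)-2,4-dimethoxy-3-[2-(2-methylbut-3-en-2-yl)-1H-indol-3-yl]-5-(3-methylbut-2-en-1-yl)phenol
Product: 18 3-hydroxy-5-(1H-indol-3-yl)-2-[2-(2-methylbut-3-en-2-yl)-1H-indol-3-yl]-6-(3-methylbut-2-en-1-yl)cyclohexa-2,5-diene-1,4-dione, via methoxyquinone 17 (not isolated)
Conditions: PhI(OAc)2 (1.1 equiv), MeCN/H2O 4:1, 0 °C; then 2 M NaOH, MeOH, rt to 40 °C; 1 M HCl
Reagents that add atoms: water, O; sodium hydroxide, [Na+].[OH-]
Why: Hypervalent-iodine oxidation of a para-methoxyphenol to the para-quinone (water adds at the methoxy-bearing carbon and methanol is lost) followed by addition–elimination hydrolysis of the vinylogous ester by hydroxide, which gives the hydroxyquinone anion and, on acidification, the target; no stereocentre.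

**Compound list**
1 | N-methoxy-N-methylacetamide | CC(=O)N(C)OC | starting material
2 | prenylmagnesium chloride | CC(C)=CC[Mg]Cl | starting material
3 | 3,3-dimethylpent-4-en-2-one | CC(=O)C(C)(C)C=C | intermediate
4 | diethyl 3,3-dimethylpenta-1,4-dien-2-yl phosphate | C=C(OP(=O)(OCC)OCC)C(C)(C)C=C | intermediate (not isolated)
5 | 3,3-dimethylpent-4-en-1-yne | C#CC(C)(C)C=C | intermediate
6 | 2,6-dimethoxy-1,4-benzoquinone | COC1=CC(=O)C=C(OC)C1=O | starting material
7 | (triethylsilyl)acetylene | C#C[Si](CC)(CC)CC | starting material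
8 | 4-(3,3-dimethylpent-4-en-1-yn-1-yl)-4-hydroxy-3,5-dimethoxycyclohexa-2,5-dien-1-one | COC1=CC(=O)C=C(OC)C1(O)C#CC(C)(C)C=C | intermediate (not isolated)
9 | 1-(3,3-dimethylpent-4-en-1-yn-1-yl)-2,6-dimethoxy-4-[(triethylsilyl)ethynyl]cyclohexa-2,5-diene-1,4-diol (cis/trans mixture) | COC1=CC(O)(C#C[Si](CC)(CC)CC)C=C(OC)C1(O)C#CC(C)(C)C=C | intermediate (not isolated)
10 | 2-(3,3-dimethylpent-4-en-1-yn-1-yl)-1,3-dimethoxy-5-[(triethylsilyl)ethynyl]benzene | COc1cc(C#C[Si](CC)(CC)CC)cc(OC)c1C#CC(C)(C)C=C | intermediate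
11 | 1-tert-butoxy-3-(3,3-dimethylpent-4-en-1-yn-1-yl)-2,4-dimethoxy-6-[(triethylsilyl)ethynyl]benzene | COc1c(C#CC(C)(C)C=C)c(OC)cc(C#C[Si](CC)(CC)CC)c1OC(C)(C)C | intermediate
12 | prenyl bromide | CC(C)=CCBr | starting material
13 | 1-tert-butoxy-3-(3,3-dimethylpent-4-en-1-yn-1-yl)-2,4-dimethoxy-5-(3-methylbut-2-en-1-yl)-6-[(triethylsilyl)ethynyl]benzene | COc1c(C#CC(C)(C)C=C)c(OC)c(CC=C(C)C)c(C#C[Si](CC)(CC)CC)c1OC(C)(C)C | intermediate
14 | 2-iodoaniline | Nc1ccccc1I | starting material
15 | 1-tert-butoxy-2,4-dimethoxy-3-[2-(2-methylbut-3-en-2-yl)-1H-indol-3-yl]-5-(3-methylbut-2-en-1-yl)-6-[2-(triethylsilyl)-1H-indol-3-yl]benzene | COc1c(-c2c(C(C)(C)C=C)[nH]c3ccccc23)c(OC)c(CC=C(C)C)c(-c2c([Si](CC)(CC)CC)[nH]c3ccccc23)c1OC(C)(C)C | intermediate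
16 | 6-(1H-indol-3-yl)-2,4-dimethoxy-3-[2-(2-methylbut-3-en-2-yl)-1H-indol-3-yl]-5-(3-methylbut-2-en-1-yl)phenol | COc1c(-c2c(C(C)(C)C=C)[nH]c3ccccc23)c(OC)c(CC=C(C)C)c(-c2c[nH]c3ccccc23)c1O | intermediate
17 | 5-(1H-indol-3-yl)-3-methoxy-2-[2-(2-methylbut-3-en-2-yl)-1H-indol-3-yl]-6-(3-methylbut-2-en-1-yl)cyclohexa-2,5-diene-1,4-dione | COC1=C(c2c(C(C)(C)C=C)[nH]c3ccccc23)C(=O)C(CC=C(C)C)=C(c2c[nH]c3ccccc23)C1=O | intermediate (not isolated)
18 | 3-hydroxy-5-(1H-indol-3-yl)-2-[2-(2-methylbut-3-en-2-yl)-1H-indol-3-yl]-6-(3-methylbut-2-en-1-yl)cyclohexa-2,5-diene-1,4-dione | C=CC(C)(C)c1[nH]c2ccccc2c1C1=C(O)C(=O)C(c2c[nH]c3ccccc23)=C(CC=C(C)C)C1=O | target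

**Totals**
Total step count: 8. Longest linear sequence: 8 (steps 1 to 8; compounds 6, 7, 12 and 14 are bought).

**Steps most likely to fail and their fallbacks**

Step 6 (twofold Larock heteroannulation). Both alkynes sit between two ortho substituents of a hexasubstituted benzene, and one carries a tertiary alkyl group. Carbopalladation may therefore be slow, the C–N reductive elimination from the crowded vinylpalladium species may stall, and the terminal vinyl group could undergo Heck arylation. The fallback sets out from 13 and comes back at 15, replacing palladium-mediated C–N bond formation by nitrene C–H insertion. Both alkynes of 13 are hydroarylated with 1-iodo-2-nitrobenzene under reductive Heck conditions (Pd(OAc)2, PPh3, HCO2Na, DMF, 60 °C; syn addition, aryl on the arene-bearing carbon) to give the diene 1-tert-butoxy-3-[(1Z)-3,3-dimethyl-1-(2-nitrophenyl)penta-1,4-dien-1-yl]-2,4-dimethoxy-5-(3-methylbut-2-en-1-yl)-6-[(Z)-1-(2-nitrophenyl)-2-(triethylsilyl)ethenyl]benzene F1. A double Cadogan–Sundberg reductive cyclisation (P(OEt)3, 160 °C) then closes both pyrrole rings at once onto the vinylic C–H bonds and delivers 15.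

Step 3 (one-pot double alkynylation and SnCl2 aromatisation). The second acetylide must add to a doubly vinylogous ester carbonyl that already carries a lithium alkoxide, and the bis-enol-ether diol 9 may hydrolyse under acid instead of aromatising. If the first addition goes to the other carbonyl, the two acetylides are simply added in the reverse order. The fallback sets out from quinol 8 (isolated after the first addition of 5 to 6) and comes back at 10, replacing the second 1,2-addition by a cross-coupling. Quinol 8 is reduced with Zn in AcOH to the phenol 4-(3,3-dimethylpent-4-en-1-yn-1-yl)-3,5-dimethoxyphenol F2. Treatment with Tf2O and pyridine in CH2Cl2 gives 4-(3,3-dimethylpent-4-en-1-yn-1-yl)-3,5-dimethoxyphenyl trifluoromethanesulfonate F3. Sonogashira coupling of F3 with 7 (Pd(PPh3)4, CuI, Et3N, DMF, 60 °C) gives 10.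

Step 8 (phenol oxidation beside two free indoles). The oxidised phenol could be trapped by the unsubstituted C2 of the ring B indole, or the indoles could be oxidised by the iodine reagent. The fallback sets out from 15 and comes back at 18, oxidising the arene while C2 of that indole is still blocked by silicon. Oxidative dealkylation of the para tert-butoxy/methoxy pair of 15 with (NH4)2Ce(NO3)6 in MeCN/H2O at 0 °C gives the quinone 3-methoxy-2-[2-(2-methylbut-3-en-2-yl)-1H-indol-3-yl]-6-(3-methylbut-2-en-1-yl)-5-[2-(triethylsilyl)-1H-indol-3-yl]cyclohexa-2,5-diene-1,4-dione F4. Desilylation with Bu4NF in wet THF, hydrolysis with aqueous NaOH in MeOH and acidification then give 18.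

**Further compounds**
F1 | step 6 | 1-tert-butoxy-3-[(1Z)-3,3-dimethyl-1-(2-nitrophenyl)penta-1,4-dien-1-yl]-2,4-dimethoxy-5-(3-methylbut-2-en-1-yl)-6-[(Z)-1-(2-nitrophenyl)-2-(triethylsilyl)ethenyl]benzene | COc1c(/C(c2ccccc2[N+](=O)[O-])=C\C(C)(C)C=C)c(OC)c(CC=C(C)C)c(/C(c2ccccc2[N+](=O)[O-])=C\[Si](CC)(CC)CC)c1OC(C)(C)C
F2 | step 3 | 4-(3,3-dimethylpent-4-en-1-yn-1-yl)-3,5-dimethoxyphenol | COc1cc(O)cc(OC)c1C#CC(C)(C)C=C
F3 | step 3 | 4-(3,3-dimethylpent-4-en-1-yn-1-yl)-3,5-dimethoxyphenyl trifluoromethanesulfonate | COc1cc(OS(=O)(=O)C(F)(F)F)cc(OC)c1C#CC(C)(C)C=C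
F4 | step 8 | 3-methoxy-2-[2-(2-methylbut-3-en-2-yl)-1H-indol-3-yl]-6-(3-methylbut-2-en-1-yl)-5-[2-(triethylsilyl)-1H-indol-3-yl]cyclohexa-2,5-diene-1,4-dione | COC1=C(c2c(C(C)(C)C=C)[nH]c3ccccc23)C(=O)C(CC=C(C)C)=C(c2c([Si](CC)(CC)CC)[nH]c3ccccc23)C1=O
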